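**Assumption:** the target has no stereocentre (the bridging CH carries two identical rings, and every ring carbon is sp2 or bears two identical methyl groups), so it is a single achiral compound and no asymmetric step is needed.

**Retrosynthetic overview**
- Watsonianone A ⇒ cut the CH–CH2 bond at the bridging carbon: isobutyl radical (from isobutyl iodide) adds to the central methine of a methine-bridged bis(syncarpic acid).
- Methine-bridged bis(syncarpic acid) ⇒ two syncarpic acids plus one CH unit from trimethyl orthoformate, assembled in the same flask as the radical addition.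
- Syncarpic acid ⇒ Dieckmann closure (CH2–CO bond) of an acyclic triketide methyl ester, itself built by two enolate acylations from methyl isobutyrate, isobutyryl chloride and acetyl chloride.
- Ring order: the only ring type, the six-membered trione carbocycle, is closed in step 2; two copies are joined through the bridging carbon in step 3; no further ring is formed.

**Step 1**
Reactants: 1 methyl 2-methylpropanoate (methyl isobutyrate); 2 2-methylpropanoyl chloride (isobutyryl chloride)
Product: 3 methyl 2,2,4-trimethyl-3-oxopentanoate
Conditions: LiN(iPr)2 (LDA, commercial solution, 1.05 equiv), THF, –78 °C; then 2 (1.0 equiv), –78 °C → rt; aq. NH4Cl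
Reagents that add atoms: none
Why: Crossed Claisen acylation, in which the fully preformed lithium ester enolate is C-acylated by the acid chloride and the product, having a quaternary carbon between its carbonyls, cannot be acylated again there; no stereocentre is formed.

**Step 2**
Reactants: 3 methyl 2,2,4-trimethyl-3-oxopentanoate; 4 acetyl chloride
Product: 6 syncarpic acid (5-hydroxy-2,2,6,6-tetramethylcyclohex-4-ene-1,3-dione), via methyl 2,2,4,4-tetramethyl-3,5-dioxohexanoate 5 (not isolated)
Conditions: LiN(iPr)2 (1.05 equiv), THF, –78 → 0 °C; 4 (1.0 equiv), –78 °C; then LiN(iPr)2 (2.2 equiv), –78 °C → rt; 1 M HCl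
Reagents that add atoms: none
Why: LDA removes the only enolisable proton of 3 (the isopropyl methine), the ester-chelated lithium enolate is C-acetylated (Claisen-type acylation) to 5, and the kinetic methyl-ketone enolate of 5 then closes the ring by a gem-dimethyl-assisted Dieckmann condensation driven by the stabilised syncarpate anion; no stereocentre is formed.

**Step 3**
Reactants: 6 syncarpic acid (2 equiv); 7 trimethyl orthoformate (trimethoxymethane, 1 equiv); 8 1-iodo-2-methylpropane (isobutyl iodide, 3 equiv)
Product: 11 watsonianone A (2,2'-(3-methylbutane-1,1-diyl)bis(3-hydroxy-4,4,6,6-tetramethylcyclohex-2-ene-1,5-dione)), via 2-(methoxymethylidene)-4,4,6,6-tetramethylcyclohexane-1,3,5-trione 9 (not isolated), via 2-[(2-hydroxy-3,3,5,5-tetramethyl-4,6-dioxocyclohex-1-en-1-yl)methylidene]-4,4,6,6-tetramethylcyclohexane-1,3,5-trione 10 (not isolated)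
Conditions: 7, PhMe, 100 °C, then MeOH–PhMe azeotrope distilled off; then 8, (Me3Si)3SiH (1.5 equiv, syringe pump), AIBN (0.2 equiv), PhMe, 80 °C; MeOH, 1 M HCl work-up
Reagents that add atoms: none
Why: Proposed new method: the acidic enol 6 condenses twice with the orthoester (addition–elimination through 9) to give 10, which stays neutral and intramolecularly hydrogen-bonded in base-free toluene and whose central CH is the β-carbon of a 2-alkylidene-1,3-dione, so the nucleophilic primary isobutyl radical (iodine abstraction from 8 by (Me3Si)3Si•) adds there and the resulting electrophilic 1,3-dicarbonyl radical takes H from the hydridic Si–H in a polarity-matched chain before tautomerising to the bis-enol; the closest known reaction type is the tin-free Giese addition of alkyl iodides to alkylidene malonates and alkylidene Meldrum's acids, and the new sp3 carbon bears two identical rings so it is not a stereocentre.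

**Compound list**
1 | methyl 2-methylpropanoate (methyl isobutyrate) | COC(=O)C(C)C | starting material
2 | 2-methylpropanoyl chloride (isobutyryl chloride) | CC(C)C(Cl)=O | starting material
3 | methyl 2,2,4-trimethyl-3-oxopentanoate | COC(=O)C(C)(C)C(=O)C(C)C | intermediate
4 | acetyl chloride | CC(Cl)=O | starting material
5 | methyl 2,2,4,4-tetramethyl-3,5-dioxohexanoate | COC(=O)C(C)(C)C(=O)C(C)(C)C(C)=O | intermediate
6 | syncarpic acid (5-hydroxy-2,2,6,6-tetramethylcyclohex-4-ene-1,3-dione) | CC1(C)C(=O)C=C(O)C(C)(C)C1=O | intermediate
7 | trimethyl orthoformate (trimethoxymethane) | COC(OC)OC | starting material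
8 | 1-iodo-2-methylpropane (isobutyl iodide) | CC(C)CI | starting material
9 | 2-(methoxymethylidene)-4,4,6,6-tetramethylcyclohexane-1,3,5-trione | COC=C1C(=O)C(C)(C)C(=O)C(C)(C)C1=O | intermediate
10 | 2-[(2-hydroxy-3,3,5,5-tetramethyl-4,6-dioxocyclohex-1-en-1-yl)methylidene]-4,4,6,6-tetramethylcyclohexane-1,3,5-trione | CC1(C)C(=O)C(C)(C)C(=O)C(=CC2=C(O)C(C)(C)C(=O)C(C)(C)C2=O)C1=O | intermediate
11 | watsonianone A | CC(C)CC(C1=C(O)C(C)(C)C(=O)C(C)(C)C1=O)C1=C(O)C(C)(C)C(=O)C(C)(C)C1=O | target

**Total step count:** 3
**Longest linear sequence:** 3 (1 → 3 → 6 → 11; two equivalents of 6 are joined in step 3)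

**Steps most likely to fail**

Step 3 (highest risk). Compound 10 is a strong vinylogous acid, and any ionisation to the oxonol anion makes it a poor radical acceptor. The isobutyl radical can also be reduced by the silane before it adds, and the reaction runs on unpurified 10. The fallback sets out from compound 6 and comes back to the route at compound 11. Compound 6 is heated in excess neat trimethyl orthoformate 7 so that the neutral, non-acidic acceptor 9 can be isolated. The same radical addition of 8 ((Me3Si)3SiH, AIBN, PhMe, 80 °C) to the methoxy-bearing carbon of 9 gives 3-hydroxy-2-(1-methoxy-3-methylbutyl)-4,4,6,6-tetramethylcyclohex-2-ene-1,5-dione F1 (racemic). F1 loses methanol on silica gel or with catalytic TsOH to give 4,4,6,6-tetramethyl-2-(3-methylbutylidene)cyclohexane-1,3,5-trione F2. Conjugate addition of a second equivalent of 6 to F2 (cat. Et3N, CH2Cl2, rt) gives 11. The key CH–CH2 bond is still formed by radical addition, but to a neutral acceptor in a radical addition–elimination followed by a polar Michael step.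

Step 2. The tetrasubstituted ketone enolate of 3 may be O-acetylated instead of C-acetylated, and proton transfer from product 5 to unreacted enolate can cap conversion. The fallback sets out from compound 3 and comes back to the route at compound 5. The lithium enolate of 3 is added to acetaldehyde (THF, –78 °C, cold quench), where only C-attack is possible, to give methyl 5-hydroxy-2,2,4,4-tetramethyl-3-oxohexanoate F3 (racemic; its stereocentre is erased at once). Dess–Martin periodinane oxidation then gives 5, which is isolated and cyclised separately with LiN(iPr)2 to 6.

Step 1 (lowest risk). Proton exchange between enolate and product, or O-acylation, could lower the yield on scale. The fallback sets out from compound 2 and comes back to the route at compound 3. Dehydrochlorination of 2 with Et3N (Et2O, reflux) gives dimethylketene, which dimerises to 2,2,4,4-tetramethylcyclobutane-1,3-dione F4. Ring-opening methanolysis of F4 (cat. NaOMe, MeOH, a retro-Claisen cleavage) delivers 3 without any ester-enolate chemistry.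

**Further compounds**
F1 | step 3 | 3-hydroxy-2-(1-methoxy-3-methylbutyl)-4,4,6,6-tetramethylcyclohex-2-ene-1,5-dione (racemic) | COC(CC(C)C)C1=C(O)C(C)(C)C(=O)C(C)(C)C1=O
F2 | step 3 | 4,4,6,6-tetramethyl-2-(3-methylbutylidene)cyclohexane-1,3,5-trione | CC(C)CC=C1C(=O)C(C)(C)C(=O)C(C)(C)C1=O
F3 | step 2 | methyl 5-hydroxy-2,2,4,4-tetramethyl-3-oxohexanoate (racemic) | COC(=O)C(C)(C)C(=O)C(C)(C)C(C)O
F4 | step 1 | 2,2,4,4-tetramethylcyclobutane-1,3-dione | CC1(C)C(=O)C(C)(C)C1=O
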